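**Marchantin H (16) by a Catellani meta-alkylation of ring D: synthesis design**

## The problem

Marchantin H (16) is a macrocyclic bis(bibenzyl). Four benzene rings are held in an 18-membered ring by two CH2CH2 bridges (ring A to ring D, ring B to ring C) and two diaryl ether oxygens (ring A to ring B, ring C to ring D). The macrocycle runs through rings A and D meta, through ring B para and through ring C ortho; there is no stereocenter, so the task is one of connectivity and regiochemistry only. Ring C is the crowded ring: C1 carries the bridge, C2 the ether oxygen, C3 and C4 the hydroxyl groups, so the C2–O bond is flanked on both sides and is a poor place for a ring closure. The ring C catechol and the ring A phenol are electron-rich and oxidise easily; they must stay masked to the last step, and the ring B oxygen needs a mask that comes off while theirs stay on. The ring closure must be run at high dilution and is best placed at the unhindered ring A–O–ring B ether. On ring D the ether oxygen (C1) and the bridge carbon (C3) are separated by a single CH (C2). An iodine on C2, which arrives with 2-iodophenol, can steer palladium and norbornene to the C3–H bond and then be exchanged for hydrogen, so ring D needs no meta-functionalised building block.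

## Retrosynthesis

**16 ⇒ 15 (three O–CH3 bonds).** The three hydroxyl groups of rings A and C are carried as methyl ethers, which come with the purchased arenes 1 and 10. They leave together in the final step, so the oxidation-prone catechol is exposed only once. The forward step must cleave three methyl ethers without opening the two diaryl ethers.

**15 ⇒ 14 (ring A carbon–oxygen bond of the A–B ether).** The macrocycle is opened at the ether between rings A and B. This cut beats the ring C–D ether, whose oxygen is flanked by two substituents. It also beats a bridge-forming Wittig macrocyclization, which would add an aldehyde/phosphonium pair and a late hydrogenation. Precursor 14 is acyclic, with one free para-alkylphenol (ring B) and one aryl bromide ortho to a methoxy group (ring A). The forward reaction is a copper-mediated Ullmann etherification that must favour ring closure over oligomerization.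

**14 ⇒ 13 (O–isopropyl bond).** The ring B oxygen is masked as an isopropyl ether. This group is inert to base, ylide, diimide and every palladium intermediate of the key step, and BCl3 removes it ahead of methyl ethers.

**13 ⇒ 9 + 12 (ring D aryl–CH2 bond, key disconnection).** The bridge between rings D and A is cut at the bond to ring D, and ring D is traced to an ortho-iodo diaryl ether. A Wittig cut through the CH2–CH2 bond would need a meta-formyl ring D and a second aldehyde/phosphonium pair to be told apart from the first. A cross-coupling at a meta halide would need an alkyl metal. The Catellani cut uses a C–H bond instead and spends the iodine in the same step. Iodide 9 holds three rings and bromide 12 one. The forward reaction must alkylate once, at C3 of ring D, engage the aryl iodide of 9 but not the aryl bromide of 12, and end by hydride transfer.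

**12 ⇒ 11 ⇒ 10 (two C–Br bonds).** The ring A arm comes from 2-(4-methoxyphenyl)ethanol (10) by ring bromination ortho to the methoxy group (11) and conversion of the alcohol to the bromide (12).

**9 ⇒ 8 ⇒ 3 + 6 (CH2–CH2 bond of the ring B–C bridge, through the alkene).** The saturated bridge is traced to stilbene 8 and this to aldehyde 3 and phosphonium salt 6 (through ylide 7). The alkene must be reduced without touching the C–I bond, which rules out hydrogenation over palladium and calls for diimide.

**3 ⇒ 1 + 2 (ring C C2–O bond).** The hindered ether is made first, between two small molecules, by nucleophilic aromatic substitution of 2-iodophenol (2) on 2-fluoro-3,4-dimethoxybenzaldehyde (1). The formyl group activates the fluoride and later becomes the bridge carbon. Aldehyde 1 already carries both ring C oxygens in the right places.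

**6 ⇒ 5 ⇒ 4 (C–P bond, then carbonyl reduction).** The phosphonium salt comes from 4-isopropoxybenzaldehyde (4), a catalogue compound, by reduction to alcohol 5 and treatment with triphenylphosphine hydrobromide.

## Roads not taken

**Alternative 1:** The cut is the ring D carbon–oxygen bond of the C–D ether, with ring D held back as a cyclohexenone. The seco compound A1 is the ring C phenol tethered to a 5-substituted 3-chlorocyclohex-2-enone, with the A–B ether and both bridges already in place. With Cs2CO3 at high dilution the phenoxide would add to the β-carbon of the chloroenone and expel chloride, closing the 18-membered ring as the racemic aryl vinylogous ester A2; ring D would be aromatised afterwards.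
- Merits: addition–elimination at a β-chloroenone is much more willing than any substitution at an aromatic carbon. The crowded ring C oxygen is etherified and the ring closed in one metal-free step.
- Weak points: ring D of the target has no oxygen at the former carbonyl carbon, so the carbonyl must be removed and the ring dehydrogenated on the macrocycle. Reduction of a vinylogous ester followed by acid normally ejects the β-oxygen substituent, which here is the ether just made. A safe detour costs several steps. The chloroenone also has to be built from a 5-substituted cyclohexane-1,3-dione, and a stereocenter is made only to be erased.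
- Comparison: in the ring closure itself this road is probably better than step 10, being milder and closing at the hindered oxygen. The chosen plan sets against this that all four rings are bought aromatic, that nothing but deprotection follows the macrocyclization, and that the hindered ether is made by a simple early substitution.

**Alternative 2:** The cut is the same ring A carbon–oxygen bond as in step 10, but made by phenol oxidation. The seco bisphenol A3 would carry a 2,6-dibromophenol as ring A and a 2,6-dichlorophenol as ring B. Tl(NO3)3 (trivalent thallium) followed by Zn would join the ring B oxygen to a brominated ortho carbon of ring A, giving the trihalogenated macrocycle A4. The remaining bromine and two chlorines would then be removed by hydrogenolysis before demethylation.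
- Merits: the ring closes at or below room temperature, the halogen pattern decides which phenol is oxidised, and the ring A hydroxyl emerges free.
- Weak points: a toxic thallium salt is used in stoichiometric amount. Four halogens are installed and three removed. The oxidant must spare the electron-rich dimethoxy ring C. The plan also says nothing about how rings C and D and the two bridges are assembled, so A3 still needs a fragment synthesis of the size of steps 1 to 8.
- Comparison: this road is better than step 10 in temperature and needs no selective unmasking of ring B. The chosen plan sets against it one halogen instead of four, copper instead of thallium, no dehalogenation step, and a fragment union that the alternative does not supply.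

**Alternative 3:** The cut is the ring C C2–O bond, with ring C grown from a cyclohexanedione. Rh2(OAc)4 (divalent rhodium) would turn 2-diazocyclohexane-1,3-dione A5 into a carbenoid that inserts into the O–H bond of the ring D phenol A6, which already carries the ring A arm. The product is the 2-aryloxy dione A7.
- Merits: the crowded ether forms under neutral conditions and makes no demand on the electronics of an aromatic ring C.
- Weak points: ring C must then be completed on an advanced intermediate. The ring B arm has to be added at one carbonyl carbon (organometallic addition beside an aryl bromide), the ring dehydrogenated to a phenol, and a second oxygen introduced at C4 by ortho-oxidation. That is five or more steps, and the sensitive catechol is created by oxidation rather than merely unmasked.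
- Comparison: this road is stronger where step 1 is weakest, because it does not depend on substitution at an electron-rich fluoroarene. The chosen plan sets against it a purchased ring C with all three heteroatoms and the bridge carbon in place, and an ether made in one step.

Key step: step 8

Remark on the chemistry: alkene 8 is expected as a mixture of E and Z isomers; since step 5 saturates the double bond, the mixture is carried on as such and is drawn without alkene geometry.

## Route

Step 1
Reactants: 1 2-fluoro-3,4-dimethoxybenzaldehyde; 2 2-iodophenol
Product: 3 2-(2-iodophenoxy)-3,4-dimethoxybenzaldehyde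
Conditions: K2CO3, DMA, 130 °C
Reagents that add atoms: none
Why: Nucleophilic aromatic substitution by addition–elimination; the fluoride is ortho to the formyl group, which stabilises the anionic adduct, and the aryl iodide of 2 is inert to carbonate.

Step 2
Reactants: 4 4-isopropoxybenzaldehyde
Product: 5 (4-isopropoxyphenyl)methanol
Conditions: NaBH4, MeOH, 0 °C to rt
Reagents that add atoms: none
Why: Hydride reduction of an aromatic aldehyde; the aryl isopropyl ether is not affected.

Step 3
Reactants: 5 (4-isopropoxyphenyl)methanol
Product: 6 (4-isopropoxybenzyl)triphenylphosphonium bromide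
Conditions: PPh3·HBr, MeCN, reflux
Reagents that add atoms: triphenylphosphine hydrobromide, Br.c1ccc(cc1)P(c1ccccc1)c1ccccc1
Why: The electron-rich benzylic alcohol ionises under the mild acid and the benzylic cation is captured by triphenylphosphine, a standard one-step phosphonium salt synthesis for alkoxybenzyl alcohols.

Step 4
Reactants: 6 (4-isopropoxybenzyl)triphenylphosphonium bromide; 3 2-(2-iodophenoxy)-3,4-dimethoxybenzaldehyde
Product: 8 2-(2-iodophenoxy)-1-[2-(4-isopropoxyphenyl)ethenyl]-3,4-dimethoxybenzene (E/Z mixture), via phosphorus ylide 7 (not isolated)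
Conditions: KOt-Bu, THF, 0 °C; then 3, 0 °C to rt
Reagents that add atoms: none
Why: Wittig olefination of a non-enolisable aldehyde by a semi-stabilised benzylic ylide; KOt-Bu does not touch the aryl iodide, and the alkene geometry is irrelevant because the double bond is reduced next.

Step 5
Reactants: 8 2-(2-iodophenoxy)-1-[2-(4-isopropoxyphenyl)ethenyl]-3,4-dimethoxybenzene (E/Z mixture)
Product: 9 2-(2-iodophenoxy)-1-[2-(4-isopropoxyphenyl)ethyl]-3,4-dimethoxybenzene
Conditions: TsNHNH2 (in portions), NaOAc, DME/H2O, reflux
Reagents that add atoms: none
Why: Diimide reduction; diimide from thermal decomposition of tosylhydrazide delivers two hydrogens to the stilbene double bond in a concerted step and leaves the C–I bond intact, which hydrogenation over palladium would not.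

Step 6
Reactants: 10 2-(4-methoxyphenyl)ethanol
Product: 11 2-(3-bromo-4-methoxyphenyl)ethanol
Conditions: NBS, MeCN, rt
Reagents that add atoms: N-bromosuccinimide, O=C1CCC(=O)N1Br
Why: Electrophilic aromatic bromination; the methoxy group directs ortho and para, the para position is occupied, so bromine enters ortho to the methoxy group.

Step 7
Reactants: 11 2-(3-bromo-4-methoxyphenyl)ethanol
Product: 12 2-bromo-4-(2-bromoethyl)-1-methoxybenzene
Conditions: CBr4, PPh3, CH2Cl2, 0 °C to rt
Reagents that add atoms: carbon tetrabromide, BrC(Br)(Br)Br
Why: Appel reaction; bromide displaces the alkoxyphosphonium group at the primary carbon by an SN2 step, and the aryl bromide and the ether are inert.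

Step 8
Reactants: 9 2-(2-iodophenoxy)-1-[2-(4-isopropoxyphenyl)ethyl]-3,4-dimethoxybenzene; 12 2-bromo-4-(2-bromoethyl)-1-methoxybenzene
Product: 13 2-{3-[2-(3-bromo-4-methoxyphenyl)ethyl]phenoxy}-1-[2-(4-isopropoxyphenyl)ethyl]-3,4-dimethoxybenzene
Conditions: Pd(OAc)2 (10 mol %), P(2-furyl)3 (25 mol %), norbornene (2 equiv), Cs2CO3 (3 equiv), i-PrOH (5 equiv), 12 (2.5 equiv), DME, 85 °C
Reagents that add atoms: none
Why: Catellani reaction: zerovalent palladium formed from Pd(OAc)2 and the phosphine inserts into the C–I bond of 9, norbornene inserts into the aryl–palladium bond, and carbonate-assisted palladation of the only free ortho C–H (C3 of ring D) gives the five-membered aryl–norbornyl palladacycle. The palladacycle adds the primary bromide 12 to reach tetravalent palladium, and reductive elimination forms the ring D aryl–CH2 bond. With both ortho positions now substituted, norbornene is expelled by β-carbon elimination; the aryl palladium species takes up isopropoxide, β-hydride elimination releases acetone, and C–H reductive elimination puts hydrogen where the iodine was. The closest known reaction type is the ortho alkylation of ortho-substituted aryl iodides with primary alkyl bromides ended by a hydride donor, which gives meta-disubstituted arenes. No ring is closed and no stereocenter is formed. Site selectivity is secured by the substrate: the other ortho position of the iodide carries the aryloxy group, and both ring C carbons next to the ether oxygen are substituted, so cyclisation to a dibenzofuran has no C–H to use. Chemoselectivity rests on oxidative addition of the aryl iodide running well ahead of that of the electron-rich ortho-methoxy aryl bromide in 12 and 13, and the excess of 12 offsets loss by elimination of HBr.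

Step 9
Reactants: 13 2-{3-[2-(3-bromo-4-methoxyphenyl)ethyl]phenoxy}-1-[2-(4-isopropoxyphenyl)ethyl]-3,4-dimethoxybenzene
Product: 14 4-[2-(2-{3-[2-(3-bromo-4-methoxyphenyl)ethyl]phenoxy}-3,4-dimethoxyphenyl)ethyl]phenol
Conditions: BCl3, CH2Cl2, −78 to 0 °C; then H2O
Reagents that add atoms: none
Why: Selective Lewis-acid dealkylation of an aryl isopropyl ether; the secondary alkyl group leaves from the boron–ether complex much faster than methyl, so at or below 0 °C the methyl ethers, the diaryl ether and the aryl bromide should remain.

Step 10
Reactants: 14 4-[2-(2-{3-[2-(3-bromo-4-methoxyphenyl)ethyl]phenoxy}-3,4-dimethoxyphenyl)ethyl]phenol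
Product: 15 tri-O-methylmarchantin H (the 18-membered macrocycle with methyl ethers on the ring A oxygen and both ring C oxygens)
Conditions: CuI (0.5 equiv), picolinic acid, K3PO4, DMSO, 100 °C, slow addition of 14 (final 2 mM)
Reagents that add atoms: none
Why: Intramolecular Ullmann diaryl ether synthesis; the copper phenoxide of the unhindered ring B phenol engages the ring A C–Br bond and C–O reductive elimination closes the 18-membered ring, while slow addition keeps the concentration low enough to favour ring closure over oligomerization.

Step 11
Reactants: 15 tri-O-methylmarchantin H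
Product: 16 marchantin H
Conditions: BBr3, CH2Cl2, −78 °C to rt; then MeOH, H2O
Reagents that add atoms: none
Why: BBr3 demethylation; bromide attacks the methyl carbon of each boron–ether complex, whereas the diaryl ethers offer no sp3 carbon on oxygen and stay intact.

## Compound list

1 | 2-fluoro-3,4-dimethoxybenzaldehyde | COc1ccc(C=O)c(F)c1OC | starting material
2 | 2-iodophenol | Oc1ccccc1I | starting material
3 | 2-(2-iodophenoxy)-3,4-dimethoxybenzaldehyde | COc1ccc(C=O)c(Oc2ccccc2I)c1OC | intermediate
4 | 4-isopropoxybenzaldehyde | CC(C)Oc1ccc(C=O)cc1 | starting material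
5 | (4-isopropoxyphenyl)methanol | CC(C)Oc1ccc(CO)cc1 | intermediate
6 | (4-isopropoxybenzyl)triphenylphosphonium bromide | CC(C)Oc1ccc(C[P+](c2ccccc2)(c2ccccc2)c2ccccc2)cc1.[Br-] | intermediate
7 | (4-isopropoxybenzylidene)triphenylphosphorane (ylide, not isolated) | CC(C)Oc1ccc(C=P(c2ccccc2)(c2ccccc2)c2ccccc2)cc1 | intermediate
8 | 2-(2-iodophenoxy)-1-[2-(4-isopropoxyphenyl)ethenyl]-3,4-dimethoxybenzene, E/Z mixture | COc1ccc(C=Cc2ccc(OC(C)C)cc2)c(Oc2ccccc2I)c1OC | intermediate
9 | 2-(2-iodophenoxy)-1-[2-(4-isopropoxyphenyl)ethyl]-3,4-dimethoxybenzene | COc1ccc(CCc2ccc(OC(C)C)cc2)c(Oc2ccccc2I)c1OC | intermediate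
10 | 2-(4-methoxyphenyl)ethanol | COc1ccc(CCO)cc1 | starting material
11 | 2-(3-bromo-4-methoxyphenyl)ethanol | COc1ccc(CCO)cc1Br | intermediate
12 | 2-bromo-4-(2-bromoethyl)-1-methoxybenzene | COc1ccc(CCBr)cc1Br | intermediate
13 | 2-{3-[2-(3-bromo-4-methoxyphenyl)ethyl]phenoxy}-1-[2-(4-isopropoxyphenyl)ethyl]-3,4-dimethoxybenzene | COc1ccc(CCc2ccc(OC(C)C)cc2)c(Oc2cccc(CCc3ccc(OC)c(Br)c3)c2)c1OC | intermediate
14 | 4-[2-(2-{3-[2-(3-bromo-4-methoxyphenyl)ethyl]phenoxy}-3,4-dimethoxyphenyl)ethyl]phenol | COc1ccc(CCc2ccc(O)cc2)c(Oc2cccc(CCc3ccc(OC)c(Br)c3)c2)c1OC | intermediate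
15 | tri-O-methylmarchantin H | COc1ccc2cc1Oc1ccc(cc1)CCc1ccc(OC)c(OC)c1Oc1cccc(c1)CC2 | intermediate
16 | marchantin H | Oc1ccc2cc1Oc1ccc(cc1)CCc1ccc(O)c(O)c1Oc1cccc(c1)CC2 | target

## Step count and risks

Total: 11 steps. Longest linear sequence: 8 steps (steps 2, 3, 4, 5, 8, 9, 10, 11, from 4 to 16).

**Step 8 (key step).** Three processes could compete with the wanted path:
- Base-induced loss of HBr from the phenethyl bromide, which uses up the electrophile and feeds a styrene into Heck-type termination.
- Reduction of the aryl palladium iodide before norbornene insertion and C–H palladation, which only removes the iodine.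
- Slow addition of the bromide to the palladacycle, which lets the palladacycle collapse to a norbornane-fused benzocyclobutene.

Fallback: the ring D–CH2 bond is made by cross-coupling at a meta iodide placed beforehand. The fallback sets out from 1, 6 and 12 and comes back at 13.
- The substitution of step 1 with 3-iodophenol F1 in place of 2 would give 2-(3-iodophenoxy)-3,4-dimethoxybenzaldehyde F2.
- Wittig reaction with ylide 7 (from 6) and diimide reduction, as in steps 4 and 5, would give 2-(3-iodophenoxy)-1-[2-(4-isopropoxyphenyl)ethenyl]-3,4-dimethoxybenzene F3 and then 2-(3-iodophenoxy)-1-[2-(4-isopropoxyphenyl)ethyl]-3,4-dimethoxybenzene F4.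
- Bromide 12 would be turned with KOt-Bu into 2-bromo-4-ethenyl-1-methoxybenzene F5 and hydroborated with 9-BBN to 9-[2-(3-bromo-4-methoxyphenyl)ethyl]-9-borabicyclo[3.3.1]nonane F6.
- B-alkyl Suzuki–Miyaura coupling of F6 with F4 (Pd(dppf)Cl2, K3PO4, DMF/THF/H2O, 50 °C), the aryl iodide reacting ahead of the aryl bromide, would give 13.

**Step 10.** Intermolecular etherification is the main threat, because an 18-membered ring closes slowly and the electron-rich, ortho-substituted aryl bromide needs heat. Reductive loss of bromine at that temperature is the second.

Fallback: the same bond is closed oxidatively at room temperature. It sets out from 14 and comes back at 15.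
- Miyaura borylation of 14 (B2pin2, Pd(dppf)Cl2, KOAc, dioxane, 90 °C) would give 4-[2-(2-{3-[2-(4-methoxy-3-(4,4,5,5-tetramethyl-1,3,2-dioxaborolan-2-yl)phenyl)ethyl]phenoxy}-3,4-dimethoxyphenyl)ethyl]phenol F7.
- Cleavage of the pinacol ester (NaIO4, NH4OAc, acetone/H2O) would give the boronic acid, [5-(2-{3-[6-(4-hydroxyphenethyl)-2,3-dimethoxyphenoxy]phenyl}ethyl)-2-methoxyphenyl]boronic acid F8.
- Chan–Lam coupling of F8 (Cu(OAc)2, Et3N, 4 Å molecular sieves, CH2Cl2, air, rt, high dilution) would give 15.

**Step 1.** The substitution may be sluggish. The fluoride is activated only by the ortho formyl group, whose pull is damped by the para methoxy group, and the nucleophile is a hindered ortho-iodophenoxide. Forcing the temperature invites decomposition of the aldehyde.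

Fallback: the roles are reversed so that a strongly activated nitroarene takes the phenoxide, and the iodine is introduced last. It sets out from 6 (through ylide 7) and comes back at 9.
- 2-Hydroxy-3,4-dimethoxybenzaldehyde F9 and 1-fluoro-2-nitrobenzene F10 (K2CO3, DMF, 80 °C) would give 3,4-dimethoxy-2-(2-nitrophenoxy)benzaldehyde F11.
- Wittig reaction with 7 would give 1-[2-(4-isopropoxyphenyl)ethenyl]-3,4-dimethoxy-2-(2-nitrophenoxy)benzene F12.
- Hydrogenation (H2, Pd/C, EtOAc) would reduce the alkene and the nitro group together to 2-{6-[2-(4-isopropoxyphenyl)ethyl]-2,3-dimethoxyphenoxy}aniline F13. No halogen is present at this stage, so step 5 is not needed on this path.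
- Diazotisation (NaNO2, p-TsOH, MeCN/H2O, 0 °C) to the arenediazonium tosylate F14, followed by KI (Sandmeyer-type iodination), would give 9.

**Step 9.** The ring C methyl ether at C3 is flanked by two oxygens and is the most Lewis-basic and most strained of the three. It could be cleaved alongside the isopropyl group at the temperature that group needs, and the extra phenol would then disturb step 10.

Fallback: the ring B oxygen is carried as a benzyl ether, which is cleaved at a temperature where aryl methyl ethers do not react. It sets out from 3 and comes back at 14.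
- (4-Benzyloxybenzyl)triphenylphosphonium chloride F15 would be converted with KOt-Bu into its ylide, (4-benzyloxybenzylidene)triphenylphosphorane F16.
- Wittig reaction of F16 with 3 would give 1-[2-(4-benzyloxyphenyl)ethenyl]-2-(2-iodophenoxy)-3,4-dimethoxybenzene F17, and diimide reduction 1-[2-(4-benzyloxyphenyl)ethyl]-2-(2-iodophenoxy)-3,4-dimethoxybenzene F18.
- The conditions of step 8 with 12 would give 1-[2-(4-benzyloxyphenyl)ethyl]-2-{3-[2-(3-bromo-4-methoxyphenyl)ethyl]phenoxy}-3,4-dimethoxybenzene F19.
- BCl3 with pentamethylbenzene as cation scavenger (CH2Cl2, −78 °C) would remove the benzyl group and give 14.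

## Further compounds

F1 | step 8 | 3-iodophenol | Oc1cccc(I)c1
F2 | step 8 | 2-(3-iodophenoxy)-3,4-dimethoxybenzaldehyde | COc1ccc(C=O)c(Oc2cccc(I)c2)c1OC
F3 | step 8 | 2-(3-iodophenoxy)-1-[2-(4-isopropoxyphenyl)ethenyl]-3,4-dimethoxybenzene (E/Z mixture) | COc1ccc(C=Cc2ccc(OC(C)C)cc2)c(Oc2cccc(I)c2)c1OC
F4 | step 8 | 2-(3-iodophenoxy)-1-[2-(4-isopropoxyphenyl)ethyl]-3,4-dimethoxybenzene | COc1ccc(CCc2ccc(OC(C)C)cc2)c(Oc2cccc(I)c2)c1OC
F5 | step 8 | 2-bromo-4-ethenyl-1-methoxybenzene | COc1ccc(C=C)cc1Br
F6 | step 8 | 9-[2-(3-bromo-4-methoxyphenyl)ethyl]-9-borabicyclo[3.3.1]nonane | COc1ccc(CCB2C3CCCC2CCC3)cc1Br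
F7 | step 10 | 4-[2-(2-{3-[2-(4-methoxy-3-(4,4,5,5-tetramethyl-1,3,2-dioxaborolan-2-yl)phenyl)ethyl]phenoxy}-3,4-dimethoxyphenyl)ethyl]phenol | COc1ccc(CCc2ccc(O)cc2)c(Oc2cccc(CCc3ccc(OC)c(B4OC(C)(C)C(C)(C)O4)c3)c2)c1OC
F8 | step 10 | [5-(2-{3-[6-(4-hydroxyphenethyl)-2,3-dimethoxyphenoxy]phenyl}ethyl)-2-methoxyphenyl]boronic acid | COc1ccc(CCc2ccc(O)cc2)c(Oc2cccc(CCc3ccc(OC)c(B(O)O)c3)c2)c1OC
F9 | step 1 | 2-hydroxy-3,4-dimethoxybenzaldehyde | COc1ccc(C=O)c(O)c1OC
F10 | step 1 | 1-fluoro-2-nitrobenzene | O=[N+]([O-])c1ccccc1F
F11 | step 1 | 3,4-dimethoxy-2-(2-nitrophenoxy)benzaldehyde | COc1ccc(C=O)c(Oc2ccccc2[N+](=O)[O-])c1OC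
F12 | step 1 | 1-[2-(4-isopropoxyphenyl)ethenyl]-3,4-dimethoxy-2-(2-nitrophenoxy)benzene (E/Z mixture) | COc1ccc(C=Cc2ccc(OC(C)C)cc2)c(Oc2ccccc2[N+](=O)[O-])c1OC
F13 | step 1 | 2-{6-[2-(4-isopropoxyphenyl)ethyl]-2,3-dimethoxyphenoxy}aniline | COc1ccc(CCc2ccc(OC(C)C)cc2)c(Oc2ccccc2N)c1OC
F14 | step 1 | 2-{6-[2-(4-isopropoxyphenyl)ethyl]-2,3-dimethoxyphenoxy}benzenediazonium 4-methylbenzenesulfonate | COc1ccc(CCc2ccc(OC(C)C)cc2)c(Oc2ccccc2[N+]#N)c1OC.Cc1ccc(cc1)S(=O)(=O)[O-]
F15 | step 9 | (4-benzyloxybenzyl)triphenylphosphonium chloride | c1ccc(COc2ccc(C[P+](c3ccccc3)(c3ccccc3)c3ccccc3)cc2)cc1.[Cl-]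
F16 | step 9 | (4-benzyloxybenzylidene)triphenylphosphorane | c1ccc(COc2ccc(C=P(c3ccccc3)(c3ccccc3)c3ccccc3)cc2)cc1
F17 | step 9 | 1-[2-(4-benzyloxyphenyl)ethenyl]-2-(2-iodophenoxy)-3,4-dimethoxybenzene (E/Z mixture) | COc1ccc(C=Cc2ccc(OCc3ccccc3)cc2)c(Oc2ccccc2I)c1OC
F18 | step 9 | 1-[2-(4-benzyloxyphenyl)ethyl]-2-(2-iodophenoxy)-3,4-dimethoxybenzene | COc1ccc(CCc2ccc(OCc3ccccc3)cc2)c(Oc2ccccc2I)c1OC
F19 | step 9 | 1-[2-(4-benzyloxyphenyl)ethyl]-2-{3-[2-(3-bromo-4-methoxyphenyl)ethyl]phenoxy}-3,4-dimethoxybenzene | COc1ccc(CCc2ccc(OCc3ccccc3)cc2)c(Oc2cccc(CCc3ccc(OC)c(Br)c3)c2)c1OC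
A1 | alternative 1 | seco ring C phenol tethered to a 5-substituted 3-chlorocyclohex-2-enone (racemic) | O=C1C=C(Cl)CC(C1)CCc1ccc(OC)c(c1)Oc1ccc(cc1)CCc1ccc(OC)c(OC)c1O
A2 | alternative 1 | racemic macrocyclic aryl vinylogous ester | O=C1C=C2CC(C1)CCc1ccc(OC)c(c1)Oc1ccc(cc1)CCc1ccc(OC)c(OC)c1O2
A3 | alternative 2 | seco bisphenol with 2,6-dibromophenol ring A and 2,6-dichlorophenol ring B | Oc1c(Br)cc(cc1Br)CCc1cccc(c1)Oc1c(OC)c(OC)ccc1CCc1cc(Cl)c(O)c(Cl)c1
A4 | alternative 2 | trihalogenated di-O-methylmarchantin H | Oc1c(Br)cc2cc1Oc1c(Cl)cc(cc1Cl)CCc1ccc(OC)c(OC)c1Oc1cccc(c1)CC2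
A5 | alternative 3 | 2-diazocyclohexane-1,3-dione | O=C1CCCC(=O)C1=[N+]=[N-]
A6 | alternative 3 | 3-[2-(3-bromo-4-methoxyphenyl)ethyl]phenol | Oc1cccc(CCc2ccc(OC)c(Br)c2)c1
A7 | alternative 3 | 2-{3-[2-(3-bromo-4-methoxyphenyl)ethyl]phenoxy}cyclohexane-1,3-dione | O=C1CCCC(=O)C1Oc1cccc(CCc2ccc(OC)c(Br)c2)c1
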